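All runs were computed with constants of no real substance, and the scatter is random.

These exchanges are slow, and slowness tempts one to reckon in hours. I reckoned instead with f, the fraction of the starting complex left, so that the clock dropped out.

| setting | north-east | south-west | ochre | blue | green | amber | teal |
|---|---|---|---|---|---|---|---|
| starting complex | 0.10 M | 0.10 M | 0.10 M | 0.10 M | 0.10 M | 0.10 M | 0.10 M |
| incoming ligand | 1.5 equiv | 24 equiv | 1.00 equiv | 2.00 equiv | 4.00 equiv | 8.00 equiv | 15.0 equiv |
| remark | run made earlier | run made earlier |  |  |  |  |  |
| time |  |  | 3.0 h | 3.0 h | 3.0 h | 3.0 h | 3.0 h |

1. amount of complex with one exchanged at the end, in percent of the starting complex charged for ochre, blue, green, amber, teal, in this order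
2. the shape of the row from first to last (rises, then falls / hardly changes / rises all the way / falls, then rises / falls all the way)

- steps that have been proposed: complex with two exchanged + incoming ligand -> leaving ligand + complex with three exchanged; starting complex + incoming ligand -> leaving ligand + complex with one exchanged; incoming ligand -> decomposed reagent; complex with one exchanged -> over-reaction product; complex with three exchanged + incoming ligand -> leaving ligand + complex with four exchanged; complex with one exchanged + incoming ligand -> leaving ligand + complex with two exchanged
- "hardly changes" means that all values lie within two and a half points (for a concentration: within two and a half percent of the largest)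

| run | time / min | complex with one exchanged / % | starting complex / % |
|---|---|---|---|
| north-east | 12.0 | 7 | 94 |
| north-east | 30.0 | 11 | 87 |
| north-east | 60.0 | 15 | 76 |
| north-east | 90.0 | 18 | 70 |
| south-west | 25.0 | 9 | 14 |
| south-west | 50.0 | 4 | 1 |
| south-west | 60.0 | 3 | 3 |
| south-west | 90.0 | 0 | 0 |

(readings scatter by 1.5 percentage points)

Both exchanges take incoming ligand, so when I divided one rate by the other, the ligand and the time cancelled, however the ligand was being lost. I set the over-reaction aside. With s the ratio of the two constants, the complex with one exchanged, as a fraction of the charge, came to (f − f^s)/(s − 1).

Late in a run f^s fades, so c(starting complex)/c(complex with one exchanged) tends to s − 1. I read this from the first south-west row, where 14% of starting complex stood against 9% of complex with one exchanged at 25.0 min. The selectivity factor, the constant for loss of complex with one exchanged over that for loss of starting complex, therefore read 2.56. With that value, f^s at this south-west row came to 0.652%, less than f, so the late form could be used there. The later south-west rows stand too near zero against a scatter of 1.5 percentage points to add anything.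

The last north-east row was my check. Its 70% left gives 19.1% by the rule, and the reading was 18%.

The curve peaks at f = 54.7%, with a height of 21.4%. Scaling the north-east loss in ln f by charge and time, as though the ligand held, put ochre at 62.2%, still above the peak fraction. Scaling the south-west loss put teal at 29.3% after 25.0 min, already past it. So I committed to a row climbing to about 21.4% near blue and then falling.

The forecast gave 17%, 20%, 13%, 2.5% and 0.1%, rises, then falls, holding that “excess ligand then destroys it”.

The flasks gave 18.1%, 21.9%, 16.6%, 4.92% and 0.366%: rises, then falls.

    complex with two exchanged + incoming ligand → leaving ligand + complex with three exchanged (k = 0.00550 L mol⁻¹ min⁻¹)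
    starting complex + incoming ligand → leaving ligand + complex with one exchanged (k = 0.0400 L mol⁻¹ min⁻¹)
    incoming ligand → decomposed reagent (k = 0.00690 min⁻¹)
    complex with one exchanged → over-reaction product (k = 1.10 × 10⁻⁶ min⁻¹)
    complex with three exchanged + incoming ligand → leaving ligand + complex with four exchanged (k = 0.120 L mol⁻¹ min⁻¹)
    complex with one exchanged + incoming ligand → leaving ligand + complex with two exchanged (k = 0.0990 L mol⁻¹ min⁻¹)

On ochre the rule turned 73.6% left into 17.9%, against 18.1% in the flask. Decomposition of the ligand holds ochre back on this curve: with that step taken away, ochre stands at 21.4% rather than 18.1%, and the shape of the row turns. On teal I used s again in its late form, where 0.540% of starting complex divided by s − 1 gives 0.346%, and the flask holds 0.366%.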